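**Plan**
- Retrosynthetic cuts: the angelate O–acyl bond at C3'; the pyranone ring (O1–C2, C2–C3 and C4–C4a) back to a trimethoxyaryl piperidine; N–CH3; the piperidine C4'–C5' bond, as the C4'=C5' alkene, by retro carbonyl–olefin metathesis; the C4'–C8 bond to a Weinreb amide and an aryllithium.
- Enabling feature: piperidine C4' carries chromone C8 (flanked by the oxygens on C7 and C8a) and adjoins oxygenated C3'. The C3'–C4'(aryl) unit is therefore an α-silyloxy aryl ketone from a 3-amino-2-hydroxy acid, and C5'–C6'–N comes from an N-prenyl sulfonamide.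
- Forward order: the isoserine chain is N-sulfonylated, O-silylated, N-prenylated and joined to the arene as a ketone. The piperidine ring closes first (step 7), the pyranone ring of the chromone is annulated second (steps 11–12), and the angelate goes on last.
- Stereochemistry: C3' (S) is the carbinol carbon of (R)-isoserine; C4' (R) is set by hydrogenation of C4'=C5' anti to the C3' silyl ether; the Z alkene comes intact from angelic acid.

Key step: step 7

Assumption: (R)-isoserine and 4-(trifluoromethyl)benzenesulfonyl chloride are taken as commercial; primed locants denote the piperidine ring, unprimed ones the chromone.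

**Route**

Step 1
Reactants: 1 (R)-isoserine
Product: 2 methyl (2R)-3-amino-2-hydroxypropanoate hydrochloride
Conditions: SOCl2, MeOH, 0 °C to reflux
Reagents that add atoms: methanol, CO; thionyl chloride, O=S(Cl)Cl (source of the chloride of the salt)
Why: Fischer esterification under HCl generated in situ should give the ester as its ammonium chloride, and the acidic medium cannot epimerise C2.

Step 2
Reactants: 2 methyl (2R)-3-amino-2-hydroxypropanoate hydrochloride
Product: 3 methyl (2R)-2-hydroxy-3-{[4-(trifluoromethyl)phenyl]sulfonylamino}propanoate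
Conditions: 4-CF3C6H4SO2Cl, Et3N, CH2Cl2, 0 °C to rt
Reagents that add atoms: 4-(trifluoromethyl)benzenesulfonyl chloride, O=S(=O)(Cl)c1ccc(cc1)C(F)(F)F
Why: N-sulfonylation of the primary amine is much faster than O-sulfonylation of the secondary alcohol at 0 °C, and this electron-poor arenesulfonyl group is chosen because it should bind Lewis acids more weakly than tosyl in step 7.

Step 3
Reactants: 3 methyl (2R)-2-hydroxy-3-{[4-(trifluoromethyl)phenyl]sulfonylamino}propanoate
Product: 4 methyl (2R)-2-(tert-butyldimethylsilyloxy)-3-{[4-(trifluoromethyl)phenyl]sulfonylamino}propanoate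
Conditions: TBSCl, imidazole, DMF, rt
Reagents that add atoms: tert-butyldimethylsilyl chloride, CC(C)(C)[Si](C)(C)Cl
Why: Corey silylation of the secondary alcohol installs a bulky, weakly Lewis-basic ether, and any N-silylation of the sulfonamide is reversed on aqueous work-up.

Step 4
Reactants: 4 methyl (2R)-2-(tert-butyldimethylsilyloxy)-3-{[4-(trifluoromethyl)phenyl]sulfonylamino}propanoate; 5 prenyl bromide (1-bromo-3-methylbut-2-ene)
Product: 6 methyl (2R)-2-(tert-butyldimethylsilyloxy)-3-{(3-methylbut-2-en-1-yl)[4-(trifluoromethyl)phenyl]sulfonylamino}propanoate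
Conditions: 5, K2CO3, DMF, rt
Reagents that add atoms: prenyl bromide 5, CC(C)=CCBr
Why: SN2 N-alkylation of the acidic sulfonamide N–H with the allylic bromide should be clean, since carbonate is too weak to enolise the α-silyloxy ester and C2 is not touched.

Step 5
Reactants: 6 methyl (2R)-2-(tert-butyldimethylsilyloxy)-3-{(3-methylbut-2-en-1-yl)[4-(trifluoromethyl)phenyl]sulfonylamino}propanoate
Product: 7 (2R)-2-(tert-butyldimethylsilyloxy)-N-methoxy-N-methyl-3-{(3-methylbut-2-en-1-yl)[4-(trifluoromethyl)phenyl]sulfonylamino}propanamide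
Conditions: MeNHOMe·HCl, iPrMgCl, THF, −20 °C
Reagents that add atoms: N,O-dimethylhydroxylamine hydrochloride, CNOC.Cl
Why: Weinreb amide formation by aminolysis of the ester with the magnesium amide of N,O-dimethylhydroxylamine is a low-temperature, non-epimerising reaction that tolerates α-silyloxy esters.

Step 6
Reactants: 7 (2R)-2-(tert-butyldimethylsilyloxy)-N-methoxy-N-methyl-3-{(3-methylbut-2-en-1-yl)[4-(trifluoromethyl)phenyl]sulfonylamino}propanamide; 8 1,3,5-trimethoxybenzene
Product: 10 N-[(2R)-2-(tert-butyldimethylsilyloxy)-3-oxo-3-(2,4,6-trimethoxyphenyl)propyl]-N-(3-methylbut-2-en-1-yl)-4-(trifluoromethyl)benzenesulfonamide, via 2,4,6-trimethoxyphenyllithium 9 (not isolated)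
Conditions: 8, n-BuLi, THF, 0 °C to rt; then 7, −78 to 0 °C; aq. NH4Cl
Reagents that add atoms: 1,3,5-trimethoxybenzene 8, COc1cc(OC)cc(OC)c1 (as its 2-lithio derivative 9)
Why: Directed ortho-lithiation followed by Weinreb ketone synthesis should work because the chelated tetrahedral adduct persists until the quench, so neither over-addition nor base-induced loss of the β-sulfonamide from the ketone can occur.

Step 7
Reactants: 10 N-[(2R)-2-(tert-butyldimethylsilyloxy)-3-oxo-3-(2,4,6-trimethoxyphenyl)propyl]-N-(3-methylbut-2-en-1-yl)-4-(trifluoromethyl)benzenesulfonamide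
Product: 12 (3S)-3-(tert-butyldimethylsilyloxy)-1-{[4-(trifluoromethyl)phenyl]sulfonyl}-4-(2,4,6-trimethoxyphenyl)-1,2,3,6-tetrahydropyridine, via fused oxetane 11 (not isolated)
Conditions: FeCl3 (30 mol%), anhydrous ClCH2CH2Cl (0.02 M), rt
Reagents that add atoms: none
Why: FeCl3 binds the ketone oxygen and the prenyl alkene adds in an asynchronous, concerted [2+2] sense, C5' bonding to the carbonyl carbon C4' while the carbonyl oxygen bonds to the CMe2 carbon, to give the cis-fused oxetane 11, which then cleaves by retro-[2+2] in the other direction to the C4'=C5' alkene and acetone. The closest known reaction type is the FeCl3-catalysed ring-closing carbonyl–olefin metathesis of amino acid-derived aryl ketones bearing an N-prenyl sulfonamide, which gives N-sulfonyl dihydropyrroles and tetrahydropyridines with the α-stereocentre intact. The piperidine ring closes in a 6-exo-trig mode with respect to both π bonds, the CMe2 carbon and the carbonyl oxygen staying outside the six-membered ring and leaving together as acetone. No stereocentre is created in the product, because C3' is carried over from isoserine and the two oxetane centres vanish on fragmentation. The step needs activation of the twisted, electron-rich di-ortho-methoxy ketone in preference to the other Lewis-basic sites and no enolisation toward C3'; the electron-poor sulfonamide and the hindered silyl ether should bind FeCl3 only weakly, the medium is aprotic, and the gem-dimethyl alkene terminus with irreversible loss of acetone should favour metathesis over ene or arene-alkylation pathways.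

Step 8
Reactants: 12 (3S)-3-(tert-butyldimethylsilyloxy)-1-{[4-(trifluoromethyl)phenyl]sulfonyl}-4-(2,4,6-trimethoxyphenyl)-1,2,3,6-tetrahydropyridine
Product: 13 (3S,4R)-3-(tert-butyldimethylsilyloxy)-1-{[4-(trifluoromethyl)phenyl]sulfonyl}-4-(2,4,6-trimethoxyphenyl)piperidine
Conditions: H2 (10 bar), PtO2, EtOAc, rt
Reagents that add atoms: none
Why: Heterogeneous catalytic hydrogenation adds both hydrogens syn to the face opposite the silyl ether, which allylic 1,2-strain against the perpendicular di-ortho-methoxyaryl ring forces pseudoaxial, so hydrogen enters C4' anti to oxygen and the aryl group ends cis to it (4R).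

Step 9
Reactants: 13 (3S,4R)-3-(tert-butyldimethylsilyloxy)-1-{[4-(trifluoromethyl)phenyl]sulfonyl}-4-(2,4,6-trimethoxyphenyl)piperidine
Product: 14 (3S,4R)-3-(tert-butyldimethylsilyloxy)-4-(2,4,6-trimethoxyphenyl)piperidine
Conditions: Mg, MeOH, sonication, rt
Reagents that add atoms: none
Why: Single-electron (dissolving-metal) reductive cleavage of the S–N bond is eased by the electron-poor arene, while the silyl ether and aryl methyl ethers are inert to Mg in methanol.

Step 10
Reactants: 14 (3S,4R)-3-(tert-butyldimethylsilyloxy)-4-(2,4,6-trimethoxyphenyl)piperidine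
Product: 16 (3S,4R)-1-methyl-4-(2,4,6-trimethoxyphenyl)piperidin-3-ol, via N-methyl silyl ether 15 (not isolated)
Conditions: aq. HCHO, NaBH(OAc)3, ClCH2CH2Cl, rt; then HCl, MeOH, rt; NaOH work-up
Reagents that add atoms: formaldehyde, C=O
Why: Reductive amination through the iminium ion methylates the secondary amine, and acidic methanolysis then removes the silyl ether without affecting either stereocentre.

Step 11
Reactants: 16 (3S,4R)-1-methyl-4-(2,4,6-trimethoxyphenyl)piperidin-3-ol
Product: 18 1-{2-hydroxy-3-[(3S,4R)-3-hydroxy-1-methylpiperidin-4-yl]-4,6-dimethoxyphenyl}ethan-1-one, via O-acetyl acetophenone 17 (not isolated)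
Conditions: Ac2O, BF3·OEt2, CH2Cl2, 0 °C to rt; then aq. NaOH, MeOH, rt
Reagents that add atoms: acetic anhydride, CC(=O)OC(C)=O
Why: Friedel–Crafts acetylation at the free ring position is accompanied by BF3-chelation-assisted cleavage of the methyl ether flanked by the acetyl and piperidinyl groups, and saponification then removes the C3' acetate and the boron chelate.

Step 12
Reactants: 18 1-{2-hydroxy-3-[(3S,4R)-3-hydroxy-1-methylpiperidin-4-yl]-4,6-dimethoxyphenyl}ethan-1-one
Product: 20 8-[(3S,4R)-3-hydroxy-1-methylpiperidin-4-yl]-5,7-dimethoxy-2-methyl-4H-chromen-4-one, via aryl 1,3-diketone 19 (not isolated)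
Conditions: NaH, EtOAc, THF, reflux; then conc. HCl, MeOH, 60 °C
Reagents that add atoms: ethyl acetate, CCOC(C)=O
Why: Claisen condensation of the acetophenone enolate with ethyl acetate gives the 1,3-diketone, whose acid-catalysed cyclodehydration closes the pyranone ring, and any C3' acetate formed by transesterification is methanolysed in the same acid stage.

Step 13
Reactants: 20 8-[(3S,4R)-3-hydroxy-1-methylpiperidin-4-yl]-5,7-dimethoxy-2-methyl-4H-chromen-4-one
Product: 21 5,7-dihydroxy-8-[(3S,4R)-3-hydroxy-1-methylpiperidin-4-yl]-2-methyl-4H-chromen-4-one (rohitukine)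
Conditions: pyridine·HCl (melt), 180 °C
Reagents that add atoms: none
Why: Aryl methyl ether cleavage by SN2 attack of chloride on the protonated ethers in molten pyridine hydrochloride is a standard demethylation of 5,7-dimethoxychromones and leaves the protonated amino alcohol untouched.

Step 14
Reactants: 21 5,7-dihydroxy-8-[(3S,4R)-3-hydroxy-1-methylpiperidin-4-yl]-2-methyl-4H-chromen-4-one; 22 angelic acid ((2Z)-2-methylbut-2-enoic acid)
Product: 24 5-hydroxy-2-methyl-8-[(3S,4R)-1-methyl-3-{[(2Z)-2-methylbut-2-enoyl]oxy}piperidin-4-yl]-4-oxo-4H-chromen-7-yl (2Z)-2-methylbut-2-enoate, via angelic 2,4,6-trichlorobenzoic anhydride 23 (not isolated)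
Conditions: 22 (3.5 equiv), 2,4,6-trichlorobenzoyl chloride, Et3N, toluene–THF, rt; then 21, 80 °C
Reagents that add atoms: angelic acid 22, C/C=C(/C)C(=O)O
Why: Yamaguchi-type esterification through the mixed anhydride without a nucleophilic catalyst avoids Z-to-E isomerisation of angelates, and excess reagent should acylate both the acidic C7 phenol and the hindered C3' alcohol while the hydrogen-bonded C5 phenol stays free.

Step 15
Reactants: 24 5-hydroxy-2-methyl-8-[(3S,4R)-1-methyl-3-{[(2Z)-2-methylbut-2-enoyl]oxy}piperidin-4-yl]-4-oxo-4H-chromen-7-yl (2Z)-2-methylbut-2-enoate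
Product: 25 (3S,4R)-4-(5,7-dihydroxy-2-methyl-4-oxo-4H-chromen-8-yl)-1-methylpiperidin-3-yl (2Z)-2-methylbut-2-enoate
Conditions: K2CO3 (1.2 equiv), MeOH, 0 °C; pH 7 buffer
Reagents that add atoms: none
Why: Chemoselective transesterification removes only the aryl ester, which is an activated ester of the acidic 7-hydroxychromone, whereas the hindered, conjugated alkyl angelate at C3' should be inert to carbonate in methanol at 0 °C.

**Compound list**

1 | (R)-isoserine | NC[C@@H](O)C(=O)O | starting material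
2 | methyl (2R)-3-amino-2-hydroxypropanoate hydrochloride | Cl.NC[C@@H](O)C(=O)OC | intermediate
3 | methyl (2R)-2-hydroxy-3-{[4-(trifluoromethyl)phenyl]sulfonylamino}propanoate | O=S(=O)(NC[C@@H](O)C(=O)OC)c1ccc(cc1)C(F)(F)F | intermediate
4 | methyl (2R)-2-(tert-butyldimethylsilyloxy)-3-{[4-(trifluoromethyl)phenyl]sulfonylamino}propanoate | O=S(=O)(NC[C@@H](O[Si](C)(C)C(C)(C)C)C(=O)OC)c1ccc(cc1)C(F)(F)F | intermediate
5 | prenyl bromide | CC(C)=CCBr | starting material
6 | methyl (2R)-2-(tert-butyldimethylsilyloxy)-3-{(3-methylbut-2-en-1-yl)[4-(trifluoromethyl)phenyl]sulfonylamino}propanoate | CC(C)=CCN(C[C@@H](O[Si](C)(C)C(C)(C)C)C(=O)OC)S(=O)(=O)c1ccc(cc1)C(F)(F)F | intermediate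
7 | (2R)-2-(tert-butyldimethylsilyloxy)-N-methoxy-N-methyl-3-{(3-methylbut-2-en-1-yl)[4-(trifluoromethyl)phenyl]sulfonylamino}propanamide | CC(C)=CCN(C[C@@H](O[Si](C)(C)C(C)(C)C)C(=O)N(C)OC)S(=O)(=O)c1ccc(cc1)C(F)(F)F | intermediate
8 | 1,3,5-trimethoxybenzene | COc1cc(OC)cc(OC)c1 | starting material
9 | 2,4,6-trimethoxyphenyllithium (not isolated) | [Li]c1c(OC)cc(OC)cc1OC | intermediate
10 | N-[(2R)-2-(tert-butyldimethylsilyloxy)-3-oxo-3-(2,4,6-trimethoxyphenyl)propyl]-N-(3-methylbut-2-en-1-yl)-4-(trifluoromethyl)benzenesulfonamide | CC(C)=CCN(C[C@@H](O[Si](C)(C)C(C)(C)C)C(=O)c1c(OC)cc(OC)cc1OC)S(=O)(=O)c1ccc(cc1)C(F)(F)F | intermediate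
11 | (5R)-5-(tert-butyldimethylsilyloxy)-8,8-dimethyl-3-{[4-(trifluoromethyl)phenyl]sulfonyl}-6-(2,4,6-trimethoxyphenyl)-7-oxa-3-azabicyclo[4.2.0]octane, cis-fused, ring-fusion configuration not defined (not isolated) | CC(C)(C)[Si](C)(C)O[C@@H]1CN(S(=O)(=O)c2ccc(cc2)C(F)(F)F)CC2C(C)(C)OC12c1c(OC)cc(OC)cc1OC | intermediate
12 | (3S)-3-(tert-butyldimethylsilyloxy)-1-{[4-(trifluoromethyl)phenyl]sulfonyl}-4-(2,4,6-trimethoxyphenyl)-1,2,3,6-tetrahydropyridine | CC(C)(C)[Si](C)(C)O[C@@H]1CN(S(=O)(=O)c2ccc(cc2)C(F)(F)F)CC=C1c1c(OC)cc(OC)cc1OC | intermediate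
13 | (3S,4R)-3-(tert-butyldimethylsilyloxy)-1-{[4-(trifluoromethyl)phenyl]sulfonyl}-4-(2,4,6-trimethoxyphenyl)piperidine | CC(C)(C)[Si](C)(C)O[C@@H]1CN(S(=O)(=O)c2ccc(cc2)C(F)(F)F)CC[C@@H]1c1c(OC)cc(OC)cc1OC | intermediate
14 | (3S,4R)-3-(tert-butyldimethylsilyloxy)-4-(2,4,6-trimethoxyphenyl)piperidine | CC(C)(C)[Si](C)(C)O[C@@H]1CNCC[C@@H]1c1c(OC)cc(OC)cc1OC | intermediate
15 | (3S,4R)-3-(tert-butyldimethylsilyloxy)-1-methyl-4-(2,4,6-trimethoxyphenyl)piperidine (not isolated) | CC(C)(C)[Si](C)(C)O[C@@H]1CN(C)CC[C@@H]1c1c(OC)cc(OC)cc1OC | intermediate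
16 | (3S,4R)-1-methyl-4-(2,4,6-trimethoxyphenyl)piperidin-3-ol | O[C@@H]1CN(C)CC[C@@H]1c1c(OC)cc(OC)cc1OC | intermediate
17 | (3S,4R)-4-(3-acetyl-2-hydroxy-4,6-dimethoxyphenyl)-1-methylpiperidin-3-yl acetate, held as its difluoroboron chelate until the basic stage (not isolated) | CC(=O)O[C@@H]1CN(C)CC[C@@H]1c1c(OC)cc(OC)c(C(C)=O)c1O | intermediate
18 | 1-{2-hydroxy-3-[(3S,4R)-3-hydroxy-1-methylpiperidin-4-yl]-4,6-dimethoxyphenyl}ethan-1-one | O[C@@H]1CN(C)CC[C@@H]1c1c(OC)cc(OC)c(C(C)=O)c1O | intermediate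
19 | 1-{2-hydroxy-3-[(3S,4R)-3-hydroxy-1-methylpiperidin-4-yl]-4,6-dimethoxyphenyl}butane-1,3-dione (not isolated) | O[C@@H]1CN(C)CC[C@@H]1c1c(OC)cc(OC)c(C(=O)CC(C)=O)c1O | intermediate
20 | 8-[(3S,4R)-3-hydroxy-1-methylpiperidin-4-yl]-5,7-dimethoxy-2-methyl-4H-chromen-4-one | O[C@@H]1CN(C)CC[C@@H]1c1c(OC)cc(OC)c2c(=O)cc(C)oc12 | intermediate
21 | 5,7-dihydroxy-8-[(3S,4R)-3-hydroxy-1-methylpiperidin-4-yl]-2-methyl-4H-chromen-4-one (rohitukine) | O[C@@H]1CN(C)CC[C@@H]1c1c(O)cc(O)c2c(=O)cc(C)oc12 | intermediate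
22 | angelic acid, (2Z)-2-methylbut-2-enoic acid | C/C=C(/C)C(=O)O | starting material
23 | (2Z)-2-methylbut-2-enoic 2,4,6-trichlorobenzoic anhydride (not isolated) | C/C=C(/C)C(=O)OC(=O)c1c(Cl)cc(Cl)cc1Cl | intermediate
24 | 5-hydroxy-2-methyl-8-[(3S,4R)-1-methyl-3-{[(2Z)-2-methylbut-2-enoyl]oxy}piperidin-4-yl]-4-oxo-4H-chromen-7-yl (2Z)-2-methylbut-2-enoate | C/C=C(/C)C(=O)O[C@@H]1CN(C)CC[C@@H]1c1c(OC(=O)/C(C)=C\C)cc(O)c2c(=O)cc(C)oc12 | intermediate
25 | (3S,4R)-4-(5,7-dihydroxy-2-methyl-4-oxo-4H-chromen-8-yl)-1-methylpiperidin-3-yl (2Z)-2-methylbut-2-enoate | C/C=C(/C)C(=O)O[C@@H]1CN(C)CC[C@@H]1c1c(O)cc(O)c2c(=O)cc(C)oc12 | target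

**Step count and risks**

Total step count: 15. Longest linear sequence: 15 steps, from 1 to 25; compounds 5, 8 and 22 enter as purchased materials.

Steps most likely to fail:

1. Step 7. The catalyst may be sequestered by the methoxy, sulfonamide or silyl ether oxygens, so the twisted, electron-rich ketone is never activated. Alternatively the Lewis acid may strip the silyl ether, or cationic intermediates may alkylate the arene. Fallback, using olefin–olefin metathesis for the same C4'=C5' bond and ring: setting out from 10, non-basic methylenation with the Tebbe reagent Cp2Ti(μ-Cl)(μ-CH2)AlMe2 (THF, pyridine, −40 °C to rt) would give N-[(2S)-2-(tert-butyldimethylsilyloxy)-3-(2,4,6-trimethoxyphenyl)but-3-en-1-yl]-N-(3-methylbut-2-en-1-yl)-4-(trifluoromethyl)benzenesulfonamide F1. Ring-closing metathesis with the second-generation Grubbs catalyst RuCl2(=CHPh)(H2IMes)(PCy3) in toluene at 80 °C would then expel 2-methylpropene and come back to the route at 12.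

2. Step 8. Facial selectivity may be poor. The metal may also move the double bond into the C3'=C4' position, giving a silyl enol ether and erasing C3', or may hydrogenolyse the allylic C–O bond. Fallback, which gives up the chiral-pool C3' and resets both centres by catalyst control: setting out from 12, Bu4NF in THF would give (3S)-1-{[4-(trifluoromethyl)phenyl]sulfonyl}-4-(2,4,6-trimethoxyphenyl)-1,2,3,6-tetrahydropyridin-3-ol F2. Dess–Martin oxidation would give 1-{[4-(trifluoromethyl)phenyl]sulfonyl}-4-(2,4,6-trimethoxyphenyl)-1,6-dihydropyridin-3(2H)-one F3. Hydrogenation of the enone over Pd/C would give the configurationally labile 1-{[4-(trifluoromethyl)phenyl]sulfonyl}-4-(2,4,6-trimethoxyphenyl)piperidin-3-one F4. Asymmetric transfer hydrogenation under dynamic kinetic resolution, with RuCl(p-cymene)(TsDPEN) of the ligand hand matched to the 3S carbinol and HCO2H/Et3N, would give the cis alcohol (3S,4R)-1-{[4-(trifluoromethyl)phenyl]sulfonyl}-4-(2,4,6-trimethoxyphenyl)piperidin-3-ol F5. Silylation with TBSOTf and 2,6-lutidine would come back to the route at 13.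

3. Step 14. The angeloyl unit may isomerise from Z to E during activation, and acylation of the hindered axial C3' hydroxyl of a poorly soluble triol may stall. Fallback, which builds the Z alkene by olefination after the ester bond is made: setting out from 21, DCC/DMAP esterification with 2-[bis(2,2,2-trifluoroethoxy)phosphoryl]propanoic acid, a saturated acid that cannot isomerise, would give 5-hydroxy-2-methyl-8-[(3S,4R)-1-methyl-3-({2-[bis(2,2,2-trifluoroethoxy)phosphoryl]propanoyl}oxy)piperidin-4-yl]-4-oxo-4H-chromen-7-yl 2-[bis(2,2,2-trifluoroethoxy)phosphoryl]propanoate F6. Still–Gennari olefination with acetaldehyde (KN(SiMe3)2, 18-crown-6, THF, −78 °C) would form both Z-configured 2-methylbut-2-enoates and come back to the route at 24, from which step 15 proceeds unchanged.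

**Further compounds**

F1 | step 7 | N-[(2S)-2-(tert-butyldimethylsilyloxy)-3-(2,4,6-trimethoxyphenyl)but-3-en-1-yl]-N-(3-methylbut-2-en-1-yl)-4-(trifluoromethyl)benzenesulfonamide | CC(C)=CCN(C[C@@H](O[Si](C)(C)C(C)(C)C)C(=C)c1c(OC)cc(OC)cc1OC)S(=O)(=O)c1ccc(cc1)C(F)(F)F
F2 | step 8 | (3S)-1-{[4-(trifluoromethyl)phenyl]sulfonyl}-4-(2,4,6-trimethoxyphenyl)-1,2,3,6-tetrahydropyridin-3-ol | O[C@@H]1CN(S(=O)(=O)c2ccc(cc2)C(F)(F)F)CC=C1c1c(OC)cc(OC)cc1OC
F3 | step 8 | 1-{[4-(trifluoromethyl)phenyl]sulfonyl}-4-(2,4,6-trimethoxyphenyl)-1,6-dihydropyridin-3(2H)-one | O=C1CN(S(=O)(=O)c2ccc(cc2)C(F)(F)F)CC=C1c1c(OC)cc(OC)cc1OC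
F4 | step 8 | 1-{[4-(trifluoromethyl)phenyl]sulfonyl}-4-(2,4,6-trimethoxyphenyl)piperidin-3-one | O=C1CN(S(=O)(=O)c2ccc(cc2)C(F)(F)F)CCC1c1c(OC)cc(OC)cc1OC
F5 | step 8 | (3S,4R)-1-{[4-(trifluoromethyl)phenyl]sulfonyl}-4-(2,4,6-trimethoxyphenyl)piperidin-3-ol | O[C@@H]1CN(S(=O)(=O)c2ccc(cc2)C(F)(F)F)CC[C@@H]1c1c(OC)cc(OC)cc1OC
F6 | step 14 | 5-hydroxy-2-methyl-8-[(3S,4R)-1-methyl-3-({2-[bis(2,2,2-trifluoroethoxy)phosphoryl]propanoyl}oxy)piperidin-4-yl]-4-oxo-4H-chromen-7-yl 2-[bis(2,2,2-trifluoroethoxy)phosphoryl]propanoate | CC(C(=O)O[C@@H]1CN(C)CC[C@@H]1c1c(OC(=O)C(C)P(=O)(OCC(F)(F)F)OCC(F)(F)F)cc(O)c2c(=O)cc(C)oc12)P(=O)(OCC(F)(F)F)OCC(F)(F)F
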